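**Retrosynthetic overview**

1. Target 38 comes from desilylation and hydrogenolysis of a protected precursor. The pyranone (ring D) is made last, by acylketene cyclisation of a β-keto dioxinone grown from an arylacetaldehyde side chain.
2. The strategy rests on the aroyl ring (ring C): ketone at C1', oxygens at C2' and C4', the CH2 link at C6'. This is the pattern of an ynone joined to a 1,3-dioxygenated diene, so ring C is built by [4+2] cycloaddition of the C4 alkynyl ketone 20 with diene 23, forming C1'–C2' and C5'–C6'.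
3. Alkynone 20 comes from amine-free Negishi acylation of the tetralone-4-carbonyl chloride. Ring B comes from Friedel–Crafts closure (C1–C8a) of a 2-aryl-3-silyloxy-3-methylglutaric anhydride.
4. The C3/C4 stereodiad comes from Sharpless epoxidation of (Z)-dienol 5 (sets C3) and anti opening of the epoxide at C2 by an arylcopper reagent (sets C4).
5. Ring order: ring B (on preformed ring A), then ring C, then ring D.

Key step: step 14

Remark: tetralone numbering is used (C1 ring ketone, C2 methylene, C3 carbinol, C4 aroyl-bearing carbon; aroyl-ring positions primed). MgI2 is assumed to cleave both ethers that sit ortho to a ketone (2'-OMe and 8-OBn), and step 16 is written on that basis.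

**Route**

Step 1
Reactants: 1 5-bromobenzene-1,3-diol
Product: 2 1,3-bis(benzyloxy)-5-bromobenzene
Conditions: BnBr, K2CO3, DMF, rt
Reagents that add atoms: benzyl bromide BrCc1ccccc1
Why: Williamson ether synthesis; both phenoxides are alkylated by SN2 and the aryl bromide is inert.

Step 2
Reactants: 3 but-2-yn-1-ol
Product: 4 (2Z)-3-iodobut-2-en-1-ol
Conditions: NaAlH2(OCH2CH2OMe)2 (Red-Al), THF, 0 °C → rt; then I2, −78 °C
Reagents that add atoms: iodine II
Why: trans-hydroalumination of the propargylic alcohol (hydride to C2, aluminium to C3 within a cyclic alkoxyaluminate) followed by iodinolysis with retention should give the Z-iodide with iodine cis to CH2OH.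

Step 3
Reactants: 4 (2Z)-3-iodobut-2-en-1-ol
Product: 5 (2Z)-3-methylhexa-2,5-dien-1-ol
Conditions: allylSnBu3, PdCl2(MeCN)2 (5 mol%), DMF, rt
Reagents that add atoms: allyltributylstannane C=CC[Sn](CCCC)(CCCC)CCCC
Why: Stille coupling; oxidative addition, transmetalation and reductive elimination proceed with retention at the alkenyl carbon, so the allyl group ends cis to CH2OH.

Step 4
Reactants: 5 (2Z)-3-methylhexa-2,5-dien-1-ol
Product: 6 [(2S,3R)-3-methyl-3-(prop-2-en-1-yl)oxiran-2-yl]methanol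
Conditions: Ti(OiPr)4, L-(+)-diethyl tartrate, t-BuOOH, 4 Å MS, CH2Cl2, −20 °C
Reagents that add atoms: tert-butyl hydroperoxide CC(C)(C)OO
Why: Sharpless asymmetric epoxidation; the titanium tartrate complex delivers oxygen to one face of the allylic alkene only, setting C3 (R, the later tetralone C3) by reagent control as for other (Z)-3,3-disubstituted allylic alcohols, and the undirected terminal alkene stays.

Step 5
Reactants: 2 1,3-bis(benzyloxy)-5-bromobenzene; 6 [(2S,3R)-3-methyl-3-(prop-2-en-1-yl)oxiran-2-yl]methanol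
Product: 8 (2R,3R)-2-[3,5-bis(benzyloxy)phenyl]-3-methylhex-5-ene-1,3-diol, via arylmagnesium bromide 7 (not isolated)
Conditions: 2, Mg, THF, 40 °C; CuI (15 mol%), then 6, THF, −30 → 0 °C (3 equiv of 7)
Reagents that add atoms: none
Why: CuI-catalysed Grignard opening of a 2,3-epoxy alcohol; C3 is fully substituted, so the arylcopper species attacks C2 by SN2 with inversion, placing the aryl group anti to the C3 oxygen and setting the later C4 centre.

Step 6
Reactants: 8 (2R,3R)-2-[3,5-bis(benzyloxy)phenyl]-3-methylhex-5-ene-1,3-diol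
Product: 9 (2S,3R)-2-[3,5-bis(benzyloxy)phenyl]-3-hydroxy-3-methylhex-5-enoic acid
Conditions: TEMPO (cat.), PhI(OAc)2, MeCN/H2O, rt
Reagents that add atoms: water O
Why: oxoammonium (TEMPO) oxidation; only the primary alcohol is oxidised, through the aldehyde hydrate, to the acid under weakly acidic conditions, while the tertiary alcohol, the alkene and the benzyl ethers are inert.

Step 7
Reactants: 9 (2S,3R)-2-[3,5-bis(benzyloxy)phenyl]-3-hydroxy-3-methylhex-5-enoic acid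
Product: 11 (2S,3R)-2-[3,5-bis(benzyloxy)phenyl]-3-methyl-3-[(triethylsilyl)oxy]hex-5-enoic acid, via triethylsilyl ester 10 (not isolated)
Conditions: Et3SiOTf (2.5 equiv), 2,6-lutidine, CH2Cl2, −78 → 0 °C; then MeOH/H2O, citric acid, 0 °C
Reagents that add atoms: triethylsilyl trifluoromethanesulfonate CC[Si](CC)(CC)OS(=O)(=O)C(F)(F)F
Why: silylation with a silyl triflate reaches the hindered tertiary alcohol, and the labile silyl ester formed alongside is hydrolysed in the mildly acidic work-up that the tertiary silyl ether survives.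

Step 8
Reactants: 11 (2S,3R)-2-[3,5-bis(benzyloxy)phenyl]-3-methyl-3-[(triethylsilyl)oxy]hex-5-enoic acid
Product: 13 (2S,3R)-2-[3,5-bis(benzyloxy)phenyl]-3-methyl-3-[(triethylsilyl)oxy]pentanedioic acid, via aldehyde acid 12 (not isolated)
Conditions: OsO4 (cat.), NaIO4, 2,6-lutidine, dioxane/H2O, rt; then NaClO2, NaH2PO4, 2-methylbut-2-ene, t-BuOH/H2O, 0 °C → rt
Reagents that add atoms: sodium periodate [Na+].[O-]I(=O)(=O)=O; sodium chlorite [Na+].[O-]Cl=O
Why: Lemieux–Johnson cleavage of the terminal alkene then Pinnick oxidation; the side arm passes from alkene to aldehyde to acid without ever being an alcohol, so no lactone can form with the other carboxyl group, and the scavenger protects the electron-rich ring from HOCl.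

Step 9
Reactants: 13 (2S,3R)-2-[3,5-bis(benzyloxy)phenyl]-3-methyl-3-[(triethylsilyl)oxy]pentanedioic acid
Product: 15 (1S,2R)-5,7-bis(benzyloxy)-2-methyl-4-oxo-2-[(triethylsilyl)oxy]-1,2,3,4-tetrahydronaphthalene-1-carboxylic acid, via cyclic anhydride 14 (not isolated)
Conditions: (CF3CO)2O (2.2 equiv), CH2Cl2, 0 °C → rt; then H2O/THF
Reagents that add atoms: none
Why: intramolecular Friedel–Crafts acylation of an α-arylglutaric anhydride; only the CH2C(=O) carbonyl can reach the ring, and attack by the ortho carbon (para to one benzyloxy group, ortho to the other) closes ring B six-membered and releases the C4 carboxylic acid with C3 and C4 untouched.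

Step 10
Reactants: 16 but-3-yn-1-ol
Product: 17 (but-3-yn-1-yloxy)triethylsilane
Conditions: Et3SiCl, imidazole, CH2Cl2, 0 °C → rt
Reagents that add atoms: chlorotriethylsilane CC[Si](Cl)(CC)CC
Why: standard silylation of a primary alcohol, chosen so that this primary ether can later be removed in the presence of the tertiary one.

Step 11
Reactants: 15 (1S,2R)-5,7-bis(benzyloxy)-2-methyl-4-oxo-2-[(triethylsilyl)oxy]-1,2,3,4-tetrahydronaphthalene-1-carboxylic acid; 17 (but-3-yn-1-yloxy)triethylsilane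
Product: 20 (3R,4S)-6,8-bis(benzyloxy)-3-methyl-3-[(triethylsilyl)oxy]-4-{5-[(triethylsilyl)oxy]pent-2-ynoyl}-3,4-dihydronaphthalen-1(2H)-one, via acid chloride 18 (not isolated), via alkynylzinc chloride 19 (not isolated)
Conditions: 15, 1-chloro-N,N,2-trimethylprop-1-en-1-amine, CH2Cl2, 0 °C → rt; 17, n-BuLi, THF, −78 °C, then ZnCl2; combine, Pd(PPh3)4 (5 mol%), THF, 0 °C → rt
Reagents that add atoms: none
Why: Negishi acylation; the acid chloride is made under neutral conditions and coupled without any amine, so the acidic C4–H is not removed (no ketene, no epimerisation), and the alkynylzinc does not add to the ring ketone.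

Step 12
Reactants: 21 1,1-dimethoxyethene
Product: 22 4,4-dimethoxybut-3-en-2-one
Conditions: AcCl, Et3N, Et2O, 0 °C → rt
Reagents that add atoms: acetyl chloride CC(=O)Cl
Why: C-acylation of a ketene acetal; the nucleophilic CH2 adds to the acid chloride and Et3N removes HCl from the oxocarbenium intermediate.

Step 13
Reactants: 22 4,4-dimethoxybut-3-en-2-one
Product: 23 1,1-dimethoxy-3-(trimethylsilyloxy)buta-1,3-diene
Conditions: LiN(iPr)2, THF, −78 °C; then Me3SiCl
Reagents that add atoms: chlorotrimethylsilane C[Si](C)(C)Cl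
Why: kinetic enolisation at the methyl group and O-silylation give the cross-conjugated silyl enol ether, used directly after distillation.

Step 14
Reactants: 20 (3R,4S)-6,8-bis(benzyloxy)-3-methyl-3-[(triethylsilyl)oxy]-4-{5-[(triethylsilyl)oxy]pent-2-ynoyl}-3,4-dihydronaphthalen-1(2H)-one; 23 1,1-dimethoxy-3-(trimethylsilyloxy)buta-1,3-diene
Product: 26 (3R,4S)-6,8-bis(benzyloxy)-4-{4-hydroxy-2-methoxy-6-[2-(triethylsilyloxy)ethyl]benzoyl}-3-methyl-3-[(triethylsilyl)oxy]-3,4-dihydronaphthalen-1(2H)-one, via cyclohexadiene cycloadduct 24 (not isolated), via aryl trimethylsilyl ether 25 (not isolated)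
Conditions: 23 (3 equiv), toluene, 110 °C, sealed tube; then MeOH, rt
Reagents that add atoms: none
Why: Diels–Alder benzannulation: the ynone is electrophilic at its β-carbon and the diene, pushed by two methoxy groups and the silyloxy group, is most nucleophilic at its CH2 terminus, so C5'–C6' forms first in an asynchronous transition state and C1'–C2' follows to give the 1,4-cyclohexadiene 24. Loss of methanol across the ring aromatises 24 to the aryl silyl ether 25, and methanol then cleaves the aryl O–Si bond to give phenol 26. The closest known reaction is the cycloaddition of acetylenic ketones and esters with 1,1-dialkoxy-3-silyloxybuta-1,3-dienes, which gives 3-alkoxy-5-hydroxyaryl carbonyl compounds. Ring C closes in a six-membered [4+2] mode with both new bonds formed in one operation, and no stereocentre is created. The step needs regioselectivity, which the matched polarisation of the two partners secures, and it needs the C3 silyl ether and the epimerisable C4–H to survive, which the neutral, base-free thermal conditions should allow.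

Step 15
Reactants: 26 (3R,4S)-6,8-bis(benzyloxy)-4-{4-hydroxy-2-methoxy-6-[2-(triethylsilyloxy)ethyl]benzoyl}-3-methyl-3-[(triethylsilyl)oxy]-3,4-dihydronaphthalen-1(2H)-one
Product: 27 (3R,4S)-6,8-bis(benzyloxy)-4-{4-(benzyloxy)-2-methoxy-6-[2-(triethylsilyloxy)ethyl]benzoyl}-3-methyl-3-[(triethylsilyl)oxy]-3,4-dihydronaphthalen-1(2H)-one
Conditions: BnOH, PPh3, DIAD, THF, 0 °C → rt
Reagents that add atoms: benzyl alcohol OCc1ccccc1
Why: Mitsunobu etherification of the acidic, unhindered 4'-phenol under neutral conditions, which keeps the C4–H and the β-silyloxy ketone away from carbonate bases.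

Step 16
Reactants: 27 (3R,4S)-6,8-bis(benzyloxy)-4-{4-(benzyloxy)-2-methoxy-6-[2-(triethylsilyloxy)ethyl]benzoyl}-3-methyl-3-[(triethylsilyl)oxy]-3,4-dihydronaphthalen-1(2H)-one
Product: 29 (3R,4S)-6-(benzyloxy)-4-[4-(benzyloxy)-2-hydroxy-6-(2-hydroxyethyl)benzoyl]-8-hydroxy-3-methyl-3-[(triethylsilyl)oxy]-3,4-dihydronaphthalen-1(2H)-one, via bis-phenol silyl ether 28 (not isolated)
Conditions: MgI2·OEt2 (5 equiv), toluene/Et2O, 50 °C; then PPTS, MeOH, 0 °C → rt
Reagents that add atoms: none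
Why: chelation-controlled ether cleavage; magnesium binds each ketone oxygen together with its ortho ether oxygen (2'-OMe, 8-OBn) and iodide removes the alkyl group by SN2 while the two unchelated benzyl ethers stay, and acid-catalysed methanolysis then frees the primary alcohol much faster than the hindered tertiary silyl ether.

Step 17
Reactants: 29 (3R,4S)-6-(benzyloxy)-4-[4-(benzyloxy)-2-hydroxy-6-(2-hydroxyethyl)benzoyl]-8-hydroxy-3-methyl-3-[(triethylsilyl)oxy]-3,4-dihydronaphthalen-1(2H)-one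
Product: 30 (3R,4S)-6-(benzyloxy)-4-[4-(benzyloxy)-2-hydroxy-6-(2-oxoethyl)benzoyl]-8-hydroxy-3-methyl-3-[(triethylsilyl)oxy]-3,4-dihydronaphthalen-1(2H)-one
Conditions: 1,1,1-triacetoxy-1,1-dihydro-1,2-benziodoxol-3(1H)-one (DMP), NaHCO3, CH2Cl2, 0 °C
Reagents that add atoms: none
Why: periodinane oxidation of the primary alcohol under buffered, non-basic conditions; the two hydrogen-bonded phenols are poor substrates, and the arylacetaldehyde is used at once.

Step 18
Reactants: 31 2,2,6-trimethyl-4H-1,3-dioxin-4-one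
Product: 32 trimethyl[(2,2-dimethyl-6-methylidene-6H-1,3-dioxin-4-yl)oxy]silane
Conditions: LiN(iPr)2, THF, −78 °C; then Me3SiCl
Reagents that add atoms: chlorotrimethylsilane C[Si](C)(C)Cl
Why: γ-deprotonation of the vinylogous ester and O-silylation give the silyl dienol ether.

Step 19
Reactants: 30 (3R,4S)-6-(benzyloxy)-4-[4-(benzyloxy)-2-hydroxy-6-(2-oxoethyl)benzoyl]-8-hydroxy-3-methyl-3-[(triethylsilyl)oxy]-3,4-dihydronaphthalen-1(2H)-one; 32 trimethyl[(2,2-dimethyl-6-methylidene-6H-1,3-dioxin-4-yl)oxy]silane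
Product: 33 (3R,4S)-6-(benzyloxy)-4-{4-(benzyloxy)-6-[3-(2,2-dimethyl-4-oxo-4H-1,3-dioxin-6-yl)-2-hydroxypropyl]-2-hydroxybenzoyl}-8-hydroxy-3-methyl-3-[(triethylsilyl)oxy]-3,4-dihydronaphthalen-1(2H)-one (both carbinol epimers)
Conditions: 32 (3 equiv), BF3·OEt2, CH2Cl2, −78 °C
Reagents that add atoms: none
Why: vinylogous Mukaiyama aldol; BF3 activates the aldehyde, which is far more electrophilic than the two hindered ketones, and the dienol ether attacks through its exocyclic CH2, while the new carbinol centre needs no control because step 20 removes it.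

Step 20
Reactants: 33 (3R,4S)-6-(benzyloxy)-4-{4-(benzyloxy)-6-[3-(2,2-dimethyl-4-oxo-4H-1,3-dioxin-6-yl)-2-hydroxypropyl]-2-hydroxybenzoyl}-8-hydroxy-3-methyl-3-[(triethylsilyl)oxy]-3,4-dihydronaphthalen-1(2H)-one
Product: 34 (3R,4S)-6-(benzyloxy)-4-{4-(benzyloxy)-6-[3-(2,2-dimethyl-4-oxo-4H-1,3-dioxin-6-yl)-2-oxopropyl]-2-hydroxybenzoyl}-8-hydroxy-3-methyl-3-[(triethylsilyl)oxy]-3,4-dihydronaphthalen-1(2H)-one
Conditions: DMP, NaHCO3, CH2Cl2, 0 °C → rt
Reagents that add atoms: none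
Why: periodinane oxidation of the secondary alcohol to the β-keto dioxinone under the same buffered conditions as step 17.

Step 21
Reactants: 34 (3R,4S)-6-(benzyloxy)-4-{4-(benzyloxy)-6-[3-(2,2-dimethyl-4-oxo-4H-1,3-dioxin-6-yl)-2-oxopropyl]-2-hydroxybenzoyl}-8-hydroxy-3-methyl-3-[(triethylsilyl)oxy]-3,4-dihydronaphthalen-1(2H)-one
Product: 36 (3R,4S)-6-(benzyloxy)-4-{4-(benzyloxy)-2-hydroxy-6-[(4-hydroxy-2-oxo-2H-pyran-6-yl)methyl]benzoyl}-8-hydroxy-3-methyl-3-[(triethylsilyl)oxy]-3,4-dihydronaphthalen-1(2H)-one, via acylketene 35 (not isolated)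
Conditions: toluene (0.005 M), 110 °C
Reagents that add atoms: none
Why: dioxinone thermolysis; retro-[4+2] loss of acetone gives the acylketene, the enol oxygen of the δ-ketone adds to the ketene carbon (six-membered), and tautomerisation gives the 4-hydroxy-2-pyranone, with high dilution and a short heating time to hold back aldol attack of the active methylene on the hindered aroyl ketone.

Step 22
Reactants: 36 (3R,4S)-6-(benzyloxy)-4-{4-(benzyloxy)-2-hydroxy-6-[(4-hydroxy-2-oxo-2H-pyran-6-yl)methyl]benzoyl}-8-hydroxy-3-methyl-3-[(triethylsilyl)oxy]-3,4-dihydronaphthalen-1(2H)-one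
Product: 37 (3R,4S)-6-(benzyloxy)-4-{4-(benzyloxy)-2-hydroxy-6-[(4-hydroxy-2-oxo-2H-pyran-6-yl)methyl]benzoyl}-3,8-dihydroxy-3-methyl-3,4-dihydronaphthalen-1(2H)-one
Conditions: HF·pyridine, pyridine, THF, 0 °C → rt
Reagents that add atoms: none
Why: fluoride-mediated desilylation in a pyridine-buffered medium, mild enough not to dehydrate the tertiary β-hydroxy ketone.

Step 23
Reactants: 37 (3R,4S)-6-(benzyloxy)-4-{4-(benzyloxy)-2-hydroxy-6-[(4-hydroxy-2-oxo-2H-pyran-6-yl)methyl]benzoyl}-3,8-dihydroxy-3-methyl-3,4-dihydronaphthalen-1(2H)-one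
Product: 38 (3R,4S)-4-{2,4-dihydroxy-6-[(4-hydroxy-2-oxo-2H-pyran-6-yl)methyl]benzoyl}-3,6,8-trihydroxy-3-methyl-3,4-dihydronaphthalen-1(2H)-one (CNP0197349.1)
Conditions: H2 (1 atm), Pd/C (10 wt% Pd on carbon), EtOAc/MeOH, rt, stopped at full debenzylation
Reagents that add atoms: none
Why: hydrogenolysis of the two remaining aryl benzyl ethers under neutral conditions; the aryl ketones, the non-benzylic tertiary alcohol and the 4-hydroxy-2-pyranone should survive a short reaction.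

**Compound list**

1 | 5-bromobenzene-1,3-diol | Oc1cc(O)cc(Br)c1 | starting material
2 | 1,3-bis(benzyloxy)-5-bromobenzene | Brc1cc(OCc2ccccc2)cc(OCc2ccccc2)c1 | intermediate
3 | but-2-yn-1-ol | CC#CCO | starting material
4 | (2Z)-3-iodobut-2-en-1-ol | OC/C=C(/C)I | intermediate
5 | (2Z)-3-methylhexa-2,5-dien-1-ol | OC/C=C(/C)CC=C | intermediate
6 | [(2S,3R)-3-methyl-3-(prop-2-en-1-yl)oxiran-2-yl]methanol | OC[C@@H]1O[C@]1(C)CC=C | intermediate
7 | [3,5-bis(benzyloxy)phenyl]magnesium bromide | Br[Mg]c1cc(OCc2ccccc2)cc(OCc2ccccc2)c1 | intermediate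
8 | (2R,3R)-2-[3,5-bis(benzyloxy)phenyl]-3-methylhex-5-ene-1,3-diol | OC[C@@H](c1cc(OCc2ccccc2)cc(OCc2ccccc2)c1)[C@](C)(O)CC=C | intermediate
9 | (2S,3R)-2-[3,5-bis(benzyloxy)phenyl]-3-hydroxy-3-methylhex-5-enoic acid | OC(=O)[C@@H](c1cc(OCc2ccccc2)cc(OCc2ccccc2)c1)[C@](C)(O)CC=C | intermediate
10 | triethylsilyl (2S,3R)-2-[3,5-bis(benzyloxy)phenyl]-3-methyl-3-[(triethylsilyl)oxy]hex-5-enoate | CC[Si](CC)(CC)OC(=O)[C@@H](c1cc(OCc2ccccc2)cc(OCc2ccccc2)c1)[C@](C)(O[Si](CC)(CC)CC)CC=C | intermediate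
11 | (2S,3R)-2-[3,5-bis(benzyloxy)phenyl]-3-methyl-3-[(triethylsilyl)oxy]hex-5-enoic acid | OC(=O)[C@@H](c1cc(OCc2ccccc2)cc(OCc2ccccc2)c1)[C@](C)(O[Si](CC)(CC)CC)CC=C | intermediate
12 | (2S,3R)-2-[3,5-bis(benzyloxy)phenyl]-3-methyl-5-oxo-3-[(triethylsilyl)oxy]pentanoic acid | OC(=O)[C@@H](c1cc(OCc2ccccc2)cc(OCc2ccccc2)c1)[C@](C)(O[Si](CC)(CC)CC)CC=O | intermediate
13 | (2S,3R)-2-[3,5-bis(benzyloxy)phenyl]-3-methyl-3-[(triethylsilyl)oxy]pentanedioic acid | OC(=O)[C@@H](c1cc(OCc2ccccc2)cc(OCc2ccccc2)c1)[C@](C)(O[Si](CC)(CC)CC)CC(=O)O | intermediate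
14 | (3S,4R)-3-[3,5-bis(benzyloxy)phenyl]-4-methyl-4-[(triethylsilyl)oxy]oxane-2,6-dione | O=C1C[C@@](C)(O[Si](CC)(CC)CC)[C@H](c2cc(OCc3ccccc3)cc(OCc3ccccc3)c2)C(=O)O1 | intermediate
15 | (1S,2R)-5,7-bis(benzyloxy)-2-methyl-4-oxo-2-[(triethylsilyl)oxy]-1,2,3,4-tetrahydronaphthalene-1-carboxylic acid | C[C@@]1(O[Si](CC)(CC)CC)CC(=O)c2c(OCc3ccccc3)cc(OCc3ccccc3)cc2[C@@H]1C(=O)O | intermediate
16 | but-3-yn-1-ol | C#CCCO | starting material
17 | (but-3-yn-1-yloxy)triethylsilane | C#CCCO[Si](CC)(CC)CC | intermediate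
18 | (1S,2R)-5,7-bis(benzyloxy)-2-methyl-4-oxo-2-[(triethylsilyl)oxy]-1,2,3,4-tetrahydronaphthalene-1-carbonyl chloride | C[C@@]1(O[Si](CC)(CC)CC)CC(=O)c2c(OCc3ccccc3)cc(OCc3ccccc3)cc2[C@@H]1C(=O)Cl | intermediate
19 | chloro{4-[(triethylsilyl)oxy]but-1-yn-1-yl}zinc | Cl[Zn]C#CCCO[Si](CC)(CC)CC | intermediate
20 | (3R,4S)-6,8-bis(benzyloxy)-3-methyl-3-[(triethylsilyl)oxy]-4-{5-[(triethylsilyl)oxy]pent-2-ynoyl}-3,4-dihydronaphthalen-1(2H)-one | C[C@@]1(O[Si](CC)(CC)CC)CC(=O)c2c(OCc3ccccc3)cc(OCc3ccccc3)cc2[C@@H]1C(=O)C#CCCO[Si](CC)(CC)CC | intermediate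
21 | 1,1-dimethoxyethene | C=C(OC)OC | starting material
22 | 4,4-dimethoxybut-3-en-2-one | COC(OC)=CC(C)=O | intermediate
23 | 1,1-dimethoxy-3-(trimethylsilyloxy)buta-1,3-diene | COC(OC)=CC(=C)O[Si](C)(C)C | intermediate
24 | (3R,4S)-6,8-bis(benzyloxy)-4-({6,6-dimethoxy-2-[2-(triethylsilyloxy)ethyl]-4-(trimethylsilyloxy)cyclohexa-1,4-dien-1-yl}carbonyl)-3-methyl-3-[(triethylsilyl)oxy]-3,4-dihydronaphthalen-1(2H)-one | C[C@@]1(O[Si](CC)(CC)CC)CC(=O)c2c(OCc3ccccc3)cc(OCc3ccccc3)cc2[C@@H]1C(=O)C1=C(CCO[Si](CC)(CC)CC)CC(O[Si](C)(C)C)=CC1(OC)OC | intermediate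
25 | (3R,4S)-6,8-bis(benzyloxy)-4-{2-methoxy-6-[2-(triethylsilyloxy)ethyl]-4-(trimethylsilyloxy)benzoyl}-3-methyl-3-[(triethylsilyl)oxy]-3,4-dihydronaphthalen-1(2H)-one | C[C@@]1(O[Si](CC)(CC)CC)CC(=O)c2c(OCc3ccccc3)cc(OCc3ccccc3)cc2[C@@H]1C(=O)c1c(OC)cc(O[Si](C)(C)C)cc1CCO[Si](CC)(CC)CC | intermediate
26 | (3R,4S)-6,8-bis(benzyloxy)-4-{4-hydroxy-2-methoxy-6-[2-(triethylsilyloxy)ethyl]benzoyl}-3-methyl-3-[(triethylsilyl)oxy]-3,4-dihydronaphthalen-1(2H)-one | C[C@@]1(O[Si](CC)(CC)CC)CC(=O)c2c(OCc3ccccc3)cc(OCc3ccccc3)cc2[C@@H]1C(=O)c1c(OC)cc(O)cc1CCO[Si](CC)(CC)CC | intermediate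
27 | (3R,4S)-6,8-bis(benzyloxy)-4-{4-(benzyloxy)-2-methoxy-6-[2-(triethylsilyloxy)ethyl]benzoyl}-3-methyl-3-[(triethylsilyl)oxy]-3,4-dihydronaphthalen-1(2H)-one | C[C@@]1(O[Si](CC)(CC)CC)CC(=O)c2c(OCc3ccccc3)cc(OCc3ccccc3)cc2[C@@H]1C(=O)c1c(OC)cc(OCc3ccccc3)cc1CCO[Si](CC)(CC)CC | intermediate
28 | (3R,4S)-6-(benzyloxy)-4-{4-(benzyloxy)-2-hydroxy-6-[2-(triethylsilyloxy)ethyl]benzoyl}-8-hydroxy-3-methyl-3-[(triethylsilyl)oxy]-3,4-dihydronaphthalen-1(2H)-one | C[C@@]1(O[Si](CC)(CC)CC)CC(=O)c2c(O)cc(OCc3ccccc3)cc2[C@@H]1C(=O)c1c(O)cc(OCc3ccccc3)cc1CCO[Si](CC)(CC)CC | intermediate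
29 | (3R,4S)-6-(benzyloxy)-4-[4-(benzyloxy)-2-hydroxy-6-(2-hydroxyethyl)benzoyl]-8-hydroxy-3-methyl-3-[(triethylsilyl)oxy]-3,4-dihydronaphthalen-1(2H)-one | C[C@@]1(O[Si](CC)(CC)CC)CC(=O)c2c(O)cc(OCc3ccccc3)cc2[C@@H]1C(=O)c1c(O)cc(OCc3ccccc3)cc1CCO | intermediate
30 | (3R,4S)-6-(benzyloxy)-4-[4-(benzyloxy)-2-hydroxy-6-(2-oxoethyl)benzoyl]-8-hydroxy-3-methyl-3-[(triethylsilyl)oxy]-3,4-dihydronaphthalen-1(2H)-one | C[C@@]1(O[Si](CC)(CC)CC)CC(=O)c2c(O)cc(OCc3ccccc3)cc2[C@@H]1C(=O)c1c(O)cc(OCc3ccccc3)cc1CC=O | intermediate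
31 | 2,2,6-trimethyl-4H-1,3-dioxin-4-one | CC1=CC(=O)OC(C)(C)O1 | starting material
32 | trimethyl[(2,2-dimethyl-6-methylidene-6H-1,3-dioxin-4-yl)oxy]silane | C=C1C=C(O[Si](C)(C)C)OC(C)(C)O1 | intermediate
33 | (3R,4S)-6-(benzyloxy)-4-{4-(benzyloxy)-6-[3-(2,2-dimethyl-4-oxo-4H-1,3-dioxin-6-yl)-2-hydroxypropyl]-2-hydroxybenzoyl}-8-hydroxy-3-methyl-3-[(triethylsilyl)oxy]-3,4-dihydronaphthalen-1(2H)-one (carbinol centre undefined) | C[C@@]1(O[Si](CC)(CC)CC)CC(=O)c2c(O)cc(OCc3ccccc3)cc2[C@@H]1C(=O)c1c(O)cc(OCc3ccccc3)cc1CC(O)CC1=CC(=O)OC(C)(C)O1 | intermediate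
34 | (3R,4S)-6-(benzyloxy)-4-{4-(benzyloxy)-6-[3-(2,2-dimethyl-4-oxo-4H-1,3-dioxin-6-yl)-2-oxopropyl]-2-hydroxybenzoyl}-8-hydroxy-3-methyl-3-[(triethylsilyl)oxy]-3,4-dihydronaphthalen-1(2H)-one | C[C@@]1(O[Si](CC)(CC)CC)CC(=O)c2c(O)cc(OCc3ccccc3)cc2[C@@H]1C(=O)c1c(O)cc(OCc3ccccc3)cc1CC(=O)CC1=CC(=O)OC(C)(C)O1 | intermediate
35 | (3R,4S)-6-(benzyloxy)-4-[4-(benzyloxy)-2-hydroxy-6-(2,4,6-trioxohex-5-en-1-yl)benzoyl]-8-hydroxy-3-methyl-3-[(triethylsilyl)oxy]-3,4-dihydronaphthalen-1(2H)-one | C[C@@]1(O[Si](CC)(CC)CC)CC(=O)c2c(O)cc(OCc3ccccc3)cc2[C@@H]1C(=O)c1c(O)cc(OCc3ccccc3)cc1CC(=O)CC(=O)C=C=O | intermediate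
36 | (3R,4S)-6-(benzyloxy)-4-{4-(benzyloxy)-2-hydroxy-6-[(4-hydroxy-2-oxo-2H-pyran-6-yl)methyl]benzoyl}-8-hydroxy-3-methyl-3-[(triethylsilyl)oxy]-3,4-dihydronaphthalen-1(2H)-one | C[C@@]1(O[Si](CC)(CC)CC)CC(=O)c2c(O)cc(OCc3ccccc3)cc2[C@@H]1C(=O)c1c(O)cc(OCc3ccccc3)cc1Cc1cc(O)cc(=O)o1 | intermediate
37 | (3R,4S)-6-(benzyloxy)-4-{4-(benzyloxy)-2-hydroxy-6-[(4-hydroxy-2-oxo-2H-pyran-6-yl)methyl]benzoyl}-3,8-dihydroxy-3-methyl-3,4-dihydronaphthalen-1(2H)-one | C[C@@]1(O)CC(=O)c2c(O)cc(OCc3ccccc3)cc2[C@@H]1C(=O)c1c(O)cc(OCc3ccccc3)cc1Cc1cc(O)cc(=O)o1 | intermediate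
38 | (3R,4S)-4-{2,4-dihydroxy-6-[(4-hydroxy-2-oxo-2H-pyran-6-yl)methyl]benzoyl}-3,6,8-trihydroxy-3-methyl-3,4-dihydronaphthalen-1(2H)-one | C[C@@]1(O)CC(=O)c2c(O)cc(O)cc2[C@@H]1C(=O)c1c(O)cc(O)cc1Cc1cc(O)cc(=O)o1 | target

**Step count and risks**

Total step count: 23. Longest linear sequence: 18 steps (steps 2–9, 11, 14–17, 19–23).

Steps most likely to fail:

1. Step 9 (Friedel–Crafts closure of ring B). The trifluoroacetic acid released may strip the tertiary silyl ether, after which the β-oxygen can be acylated and eliminated towards a naphthol. Enolisation of the activated C4 carbonyl may also erode the C4 configuration. Fallback: anionic ring closure in place of electrophilic acylation, setting out from diacid 13. Ring bromination with NBS (MeCN, 0 °C) ortho to the side chain should give (2S,3R)-2-[3,5-bis(benzyloxy)-2-bromophenyl]-3-methyl-3-[(triethylsilyl)oxy]pentanedioic acid F1. Treatment with n-BuLi (2 equiv) then t-BuLi (2 equiv) in THF at −100 °C forms the dilithium dicarboxylate and exchanges bromine for lithium to give the aryllithium dicarboxylate F2. This attacks the CH2CO2Li group (Parham cyclisation), and aqueous work-up returns the route to 15.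

2. Step 14 (key cycloaddition). The internal ynone, flanked by a bulky acyl group, may react too slowly, so that the diene decomposes or the β-silyloxy ketone eliminates on prolonged heating. Fallback: join a preformed ring C to the acid chloride through the aryl–acyl bond, setting out from 2 and 18. Bromine–lithium exchange on 2 (n-BuLi, THF, −78 °C) and opening of ethylene oxide (BF3·OEt2) should give 2-[3,5-bis(benzyloxy)phenyl]ethanol F3. Silylation (Et3SiCl, imidazole) gives {2-[3,5-bis(benzyloxy)phenyl]ethoxy}triethylsilane F4, and NBS bromination ortho to the side chain gives {2-[3,5-bis(benzyloxy)-2-bromophenyl]ethoxy}triethylsilane F5. Exchange with n-BuLi and ZnCl2 gives the arylzinc chloride F6. Negishi acylation with 18 (Pd(PPh3)4, THF) gives (3R,4S)-6,8-bis(benzyloxy)-4-{2,4-bis(benzyloxy)-6-[2-(triethylsilyloxy)ethyl]benzoyl}-3-methyl-3-[(triethylsilyl)oxy]-3,4-dihydronaphthalen-1(2H)-one F7. MgI2·OEt2 as in step 16 then cleaves the two chelated benzyl ethers, and the route is rejoined at 28.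

3. Step 16 (chelation-controlled dealkylation). The 2',6'-disubstituted aryl ketone is twisted and may chelate poorly, so demethylation may stall. Meanwhile the magnesium-bound ring ketone may promote β-elimination of the C3 silyloxy group or epimerisation at C4 on heating. Fallback: never form the methyl ether, setting out from 20. Cycloaddition under the conditions of step 14 with 1-methoxy-1,3-bis(trimethylsilyloxy)buta-1,3-diene F8 (from methyl acetoacetate by two silylations) should give, after collapse of the mixed silyl acetal and methanolysis, (3R,4S)-6,8-bis(benzyloxy)-4-{2,4-dihydroxy-6-[2-(triethylsilyloxy)ethyl]benzoyl}-3-methyl-3-[(triethylsilyl)oxy]-3,4-dihydronaphthalen-1(2H)-one F9. Mitsunobu benzylation of the unchelated 4'-hydroxyl (BnOH, PPh3, DIAD) gives (3R,4S)-6,8-bis(benzyloxy)-4-{4-(benzyloxy)-2-hydroxy-6-[2-(triethylsilyloxy)ethyl]benzoyl}-3-methyl-3-[(triethylsilyl)oxy]-3,4-dihydronaphthalen-1(2H)-one F10. MgBr2·OEt2 at rt then removes only the chelated 8-O-benzyl group, and the route is rejoined at 28.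

**Further compounds**

F1 | step 9 | (2S,3R)-2-[3,5-bis(benzyloxy)-2-bromophenyl]-3-methyl-3-[(triethylsilyl)oxy]pentanedioic acid | OC(=O)[C@@H](c1c(Br)c(OCc2ccccc2)cc(OCc2ccccc2)c1)[C@](C)(O[Si](CC)(CC)CC)CC(=O)O
F2 | step 9 | dilithium (2S,3R)-2-[3,5-bis(benzyloxy)-2-lithiophenyl]-3-methyl-3-[(triethylsilyl)oxy]pentanedioate | [Li]OC(=O)[C@@H](c1c([Li])c(OCc2ccccc2)cc(OCc2ccccc2)c1)[C@](C)(O[Si](CC)(CC)CC)CC(=O)O[Li]
F3 | step 14 | 2-[3,5-bis(benzyloxy)phenyl]ethanol | OCCc1cc(OCc2ccccc2)cc(OCc2ccccc2)c1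
F4 | step 14 | {2-[3,5-bis(benzyloxy)phenyl]ethoxy}triethylsilane | CC[Si](CC)(CC)OCCc1cc(OCc2ccccc2)cc(OCc2ccccc2)c1
F5 | step 14 | {2-[3,5-bis(benzyloxy)-2-bromophenyl]ethoxy}triethylsilane | CC[Si](CC)(CC)OCCc1cc(OCc2ccccc2)cc(OCc2ccccc2)c1Br
F6 | step 14 | chloro{2,4-bis(benzyloxy)-6-[2-(triethylsilyloxy)ethyl]phenyl}zinc | CC[Si](CC)(CC)OCCc1cc(OCc2ccccc2)cc(OCc2ccccc2)c1[Zn]Cl
F7 | step 14 | (3R,4S)-6,8-bis(benzyloxy)-4-{2,4-bis(benzyloxy)-6-[2-(triethylsilyloxy)ethyl]benzoyl}-3-methyl-3-[(triethylsilyl)oxy]-3,4-dihydronaphthalen-1(2H)-one | C[C@@]1(O[Si](CC)(CC)CC)CC(=O)c2c(OCc3ccccc3)cc(OCc3ccccc3)cc2[C@@H]1C(=O)c1c(OCc3ccccc3)cc(OCc3ccccc3)cc1CCO[Si](CC)(CC)CC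
F8 | step 16 | 1-methoxy-1,3-bis(trimethylsilyloxy)buta-1,3-diene | COC(O[Si](C)(C)C)=CC(=C)O[Si](C)(C)C
F9 | step 16 | (3R,4S)-6,8-bis(benzyloxy)-4-{2,4-dihydroxy-6-[2-(triethylsilyloxy)ethyl]benzoyl}-3-methyl-3-[(triethylsilyl)oxy]-3,4-dihydronaphthalen-1(2H)-one | C[C@@]1(O[Si](CC)(CC)CC)CC(=O)c2c(OCc3ccccc3)cc(OCc3ccccc3)cc2[C@@H]1C(=O)c1c(O)cc(O)cc1CCO[Si](CC)(CC)CC
F10 | step 16 | (3R,4S)-6,8-bis(benzyloxy)-4-{4-(benzyloxy)-2-hydroxy-6-[2-(triethylsilyloxy)ethyl]benzoyl}-3-methyl-3-[(triethylsilyl)oxy]-3,4-dihydronaphthalen-1(2H)-one | C[C@@]1(O[Si](CC)(CC)CC)CC(=O)c2c(OCc3ccccc3)cc(OCc3ccccc3)cc2[C@@H]1C(=O)c1c(O)cc(OCc3ccccc3)cc1CCO[Si](CC)(CC)CC
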